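## Structural features

The target is a humulane-type sesquiterpenoid ester: one eleven-membered carbocycle carrying a 4-hydroxy-3-methoxybenzoyl (vanilloyl) group on the oxygen at C5. The ring is numbered C1 (bearing the exocyclic CH2), C2=C3, C4 (CMe2), C5 (CH–O), C6, C7, C8 (CMe)=C9, C10, C11. It holds a conjugated diene (exocyclic C1=CH2 and the E-disubstituted C2=C3), the quaternary gem-dimethyl carbon C4, and an isolated E-trisubstituted olefin C8=C9. C5 (R) is the only stereocentre and has no stereogenic neighbour, but it sits between the fully substituted C4 and C6H2, so it is a neopentyl-type carbinol that is slow to acylate. The fragile parts are the diene and the remote olefin (acid can trigger transannular cation–olefin closure and double-bond migration), the aryl ester (bases and strong nucleophiles) and the free phenol (acidic and easily oxidised). The real difficulty is closing a medium ring that contains two E olefins while making a bond at the quaternary C4, where ionic substitution is not an option. The key step uses exactly that carbon: C4 bears two methyl groups, the oxygenated C5 and the olefinic C3, so it is the α-carbon of an isobutyrate aldol. An α,α-dimethyl-β-acyloxy acid can therefore release a tertiary C4 radical that forms C3–C4 and the ring in one event.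

## Logic of the disconnections

**27 to 26.** The aryl O–Si bond is the last one to be made good. The phenol stays masked until the end because a free phenol would compete in the acylation of C5, would be deprotonated by the base of the ring closure and would quench the photocatalyst. Nothing is gained in skeleton, but every earlier step is freed from an acidic, oxidisable group. The forward step needs a buffered fluoride source that leaves the aryl ester and the diene alone.

**26 to 25.** The exocyclic C1=CH2 bond is cut back to a C1 ketone. The carbonyl is what makes C2=C3 an electron-poor acceptor for the ring closure, and installing the methylene late exposes the acid-sensitive diene to only one further step. The forward step must be a non-basic methylenation that prefers the ketone to the aryl ester and does not enolise towards C11.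

**25 to 23 (through 24).** The ring bond C3–C4 is cut, with a carboxyl group placed on C4 and a phenylsulfonyl group on C3. C4 is quaternary, so a radical is the natural reactive form, and the acid on C4 next to the C5 oxygen is the retron of an isobutyrate aldol. The gain is the largest in the plan: the carbocycle becomes an open chain with one stereocentre. The forward step must favour 11-endo closure over attack on C8=C9 and over intermolecular addition. Two changes to the acid 23 serve this step. The phenol carries a triisopropylsilyl rather than a tert-butyldimethylsilyl group, because an aryl tert-butyldimethylsilyl ether para to an ester is cleaved by carboxylate bases in DMF. The carboxyl group is reached from a tert-butyl ester, because a methyl ester at this neopentyl position could not be hydrolysed beside the aroate and the sulfonyl enone.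

**23 to 22 to 21 to 20.** The C3–S bond is cut first, then the oxidation level of C1 is lowered, then C1–C2 is cut. The β-sulfonyl enone is too electrophilic to carry far, so it is made last by sulfinate addition to an ynone; the ynone comes from the alkynol, and the two carbons C2 and C3 come from an acetylide. This reduces the C1 end to an aldehyde. The forward steps must tolerate the free acid and the aryl ester, and the sulfinate addition must deliver the enone without further addition.

**20 to 18.** The C1 acetal C–O bonds and the tert-butyl C–O bond are restored. Both chain ends stay masked through the aldol and the acylation and are released together, before any strong electrophile exists in the molecule. The forward step must cleave both groups without strong protic acid, which would isomerise C8=C9.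

**18 to 13 and 16; 16 to 14.** The ester bond between the C5 oxygen and the aroyl carbon is cut. This separates the aromatic part, which needs only a silyl group, from the chain. The forward step must acylate a hindered secondary alcohol without touching its configuration.

**13 to 8 and 11; 11 to 9.** The C4–C5 bond is cut, which is the aldol retron. One step brings in the gem-dimethyl carbon, the carboxyl carbon and the only stereocentre. The forward step must attack the Si face of the C5 aldehyde under reagent control, since the aldehyde is achiral.

**8 to 6 to 4.** C5 is raised to the ester level, then the C6–C7 bond is cut with transposition of the olefin ([3,3] retron). The trisubstituted olefin is traded for a simple allylic alcohol whose configuration is irrelevant. The forward rearrangement must give the E olefin.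

**4 to 1 and 2.** The C9–C10 bond is cut. Two cheap fragments remain: a three-carbon acetal bromide (C10, C11, C1) and a four-carbon enal (C7, C8 with its methyl, C9). The forward step must add 1,2 to the enal.

## Other disconnections considered

**Alternative 1:** The cut is C6–C7, made by ring contraction. The thirteen-membered allyl β-keto lactone A2, (6E,11E)-5,5,12-trimethyl-8-methylidene-1-oxacyclotrideca-6,11-diene-2,4-dione, links C6 to C7 through a CO2 bridge. With Pd(PPh3)4, zerovalent palladium would ionise the allylic C7–O bond and CO2 would be lost. The enolate can form only at C6, because C4 is quaternary, and would recombine with the allyl terminus C7 to give the dienone A1, (3E,8E)-2,2,9-trimethyl-5-methylidenecycloundeca-3,8-dien-1-one.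
- In favour: the hard medium-ring C–C closure is replaced by a lactonisation to a larger ring and an intramolecular recombination. The reaction type is established. The exocyclic methylene and the diene are already in place, so no late methylenation is needed.
- Against: the allyl unit spans C7–C8–C9, and bond formation at C9 would give a nine-membered ring with an isopropenyl branch. Syn/anti interconversion of the allyl complex can erode the E geometry of C8=C9. The diene must survive the whole assembly of A2. A1 carries C5 as a ketone, so the stereocentre must still be made by enantioselective reduction next to C4 (giving A5), followed by acylation and phenol release.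
- Comparison: on ring formation this plan is the better one, since each elementary event has precedent and the chosen radical closure has none at this ring size. On stereochemistry the chosen plan is stronger, because C5 is fixed early and is a spectator in the ring closure. Step economy is about equal after the ring is made (three steps against two), but A2 needs a longer and less convergent build.

**Alternative 2:** Here C10–C11 is formed while C2–C8 of a smaller ring is cleaved. The trans-divinyl cycloheptanol A4, (1R,2S,5R)-1,2-diethenyl-5-[(4-methoxyphenyl)methoxy]-2,6,6-trimethylcycloheptan-1-ol (either trans diastereomer would converge), would be converted by KH and 18-crown-6 into its alkoxide. A chair-like [3,3] shift would then open the seven-membered ring to the enolate of A3, (5E,9R)-9-(4-methoxybenzyloxy)-6,10,10-trimethylcycloundec-5-en-1-one.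
- In favour: anionic oxy-Cope ring expansion is among the most dependable ways to an E-configured medium-ring olefin. It needs no dilution, the precursor ring is unstrained, and C5 rides through untouched.
- Against: A3 has its carbonyl at C2 and saturated C1 and C3. The target needs a methylene on C1 and the E olefin C2=C3, so a regioselective α-methylenation, conversion of the ketone into an olefin towards the neopentyl C3 with control of geometry, and an exchange of the benzyl ether for the aroate all follow. A4 itself has a quaternary carbon bearing methyl and vinyl next to a tertiary carbinol, with trans control, a gem-dimethyl group and an oxygenated centre on a seven-membered ring, which is a long synthesis in its own right.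
- Comparison: the ring-forming event is more secure than in the chosen plan and equal to it in E selectivity for C8=C9. In structural fit it is poorer, because functionality ends up one carbon away from where it is needed. In step count it is clearly longer.

**Alternative 3:** The cut is C4–C5. The acyclic aldehyde A6, (4E,8Z)-4,11-dimethyl-8-[(trimethylsilyl)methyl]dodeca-4,8,10-trienal, would be activated at C5 by a chiral Lewis acid made from BINOL and TiF4. The far terminus C4 of the pentadienylsilane would attack with loss of the silyl group, giving the alcohol A5, (1R,3E,8E)-2,2,9-trimethyl-5-methylidenecycloundeca-3,8-dien-1-ol.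
- In favour: one step would make the ring, the quaternary C4, the C5 stereocentre and the complete diene. A6 is achiral and needs no protecting group, and A5 is one acylation and one deprotection away from the target. In step economy this is the best of the four plans.
- Against: attack through the remote, fully substituted terminus must beat attack through C2, which would give a nine-membered ring, while an eleven-membered ring closes. The BINOL and TiF4 system is known for simple allylsilanes and mostly non-enolisable aldehydes in intermolecular reactions, so enantiocontrol with an enolisable aliphatic aldehyde in a macrocyclic mode is unsupported. A Lewis acid could also trigger carbonyl-ene closure of the aldehyde onto C8=C9 or protodesilylation.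
- Comparison: both plans rest on an unprecedented eleven-membered closure, so they are equal in that respect. The alternative stakes ring formation, regiochemistry and enantioselectivity on the same step. The chosen plan separates them: C5 comes from a stoichiometric, reagent-controlled aldol and the ring closure creates no stereocentre. The alternative is the better plan if the one step works; the chosen plan fails in fewer ways.

Key step: step 12

Remark: the facial sense of the promoter in step 5 is assigned by analogy with its behaviour towards unbranched aliphatic aldehydes; should it prove opposite, N-tosyl-D-valine is used and nothing else changes.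

## Route

**Step 1**
Reactants: 1 2-(2-bromoethyl)-1,3-dioxolane; 2 methacrolein
Product: 4 rac-5-(1,3-dioxolan-2-yl)-2-methylpent-1-en-3-ol, via Grignard reagent 3 (not isolated)
Conditions: Mg, THF, 25–30 °C; then 2, −20 → 0 °C; aq. NH4Cl
Reagents that add atoms: none
Why: Grignard 1,2-addition; the alkylmagnesium bromide, formed below 30 °C where this β-acetal reagent is stable, adds to the unhindered aldehyde carbon of the enal and not to the conjugate position. The new carbinol centre is racemic and is erased in step 2.

**Step 2**
Reactants: 4 rac-5-(1,3-dioxolan-2-yl)-2-methylpent-1-en-3-ol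
Product: 6 ethyl (4E)-7-(1,3-dioxolan-2-yl)-4-methylhept-4-enoate, via mixed ketene acetal 5 (not isolated)
Conditions: MeC(OEt)3 (6 equiv), EtCO2H (5 mol%), 140 °C, EtOH distilled off
Reagents that add atoms: triethyl orthoacetate, CC(OCC)(OCC)OCC
Why: Johnson–Claisen rearrangement; exchange with the orthoester and loss of ethanol give ketene acetal 5, whose chair [3,3] shift keeps the acetal-bearing chain equatorial to avoid a 1,3-diaxial clash with the ethoxy group, which should give the E olefin C8=C9 with high selectivity while forming C6–C7. Any acetal exchange with ethanol is harmless, because all acetal forms converge in step 8.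

**Step 3**
Reactants: 6 ethyl (4E)-7-(1,3-dioxolan-2-yl)-4-methylhept-4-enoate
Product: 8 (4E)-7-(1,3-dioxolan-2-yl)-4-methylhept-4-enal, via aluminium hemiacetal 7 (not isolated)
Conditions: i-Bu2AlH (1.05 equiv), CH2Cl2, −78 °C; MeOH, then aq. potassium sodium tartrate
Reagents that add atoms: none
Why: Partial reduction of an ester with diisobutylaluminium hydride; the tetrahedral aluminium hemiacetal 7 persists at −78 °C and releases the aldehyde only on hydrolysis, and the acetal and the olefin are inert.

**Step 4**
Reactants: 9 tert-butyl isobutyrate
Product: 11 [(1-tert-butoxy-2-methylprop-1-en-1-yl)oxy]trimethylsilane, via lithium enolate 10 (not isolated)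
Conditions: LiN(i-Pr)2, THF, −78 °C; Me3SiCl, −78 → 23 °C; distillation
Reagents that add atoms: chlorotrimethylsilane, C[Si](C)(C)Cl
Why: O-silylation of an ester enolate; the fully substituted enolate of a hindered tert-butyl ester is trapped on oxygen, and there is no enolate geometry to control because both substituents are methyl.

**Step 5**
Reactants: 8 (4E)-7-(1,3-dioxolan-2-yl)-4-methylhept-4-enal; 11 [(1-tert-butoxy-2-methylprop-1-en-1-yl)oxy]trimethylsilane
Product: 13 tert-butyl (3R,6E)-9-(1,3-dioxolan-2-yl)-3-hydroxy-2,2,6-trimethylnon-6-enoate, via trimethylsilyl ether 12 (not isolated)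
Conditions: N-tosyl-L-valine (1.1 equiv), BH3·THF (1.0 equiv), CH2Cl2, 0 → 23 °C; then 8, 11 (1.3 equiv), −78 °C; pH 7 buffer; K2CO3 (10 mol%), MeOH, 0 °C
Reagents that add atoms: none
Why: Asymmetric Mukaiyama aldol promoted by a stoichiometric chiral oxazaborolidinone; the boron Lewis acid binds the aldehyde, and the promoter from L-valine is expected to expose the Si face of C5 to the ketene acetal in an open transition state, which sets (R)-C5 together with the gem-dimethyl C4. The dioxolane is a far weaker electrophile than the aldehyde at −78 °C, and mild methanolysis removes the silyl group from 12.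

**Step 6**
Reactants: 14 vanillic acid
Product: 16 3-methoxy-4-(triisopropylsilyloxy)benzoic acid, via bis-silylated ester 15 (not isolated)
Conditions: i-Pr3SiCl (2.3 equiv), imidazole, DMF, 23 °C; then K2CO3, MeOH/THF/H2O, 0 °C; 1 M HCl to pH 3
Reagents that add atoms: chlorotriisopropylsilane, CC(C)[Si](Cl)(C(C)C)C(C)C
Why: Silylation of both acidic sites, then selective cleavage of the labile silyl ester, a standard way to O-silylated hydroxybenzoic acids; the hindered aryl silyl ether survives brief carbonate treatment. Triisopropylsilyl is chosen because it must later resist a carboxylate base in DMF.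

**Step 7**
Reactants: 13 tert-butyl (3R,6E)-9-(1,3-dioxolan-2-yl)-3-hydroxy-2,2,6-trimethylnon-6-enoate; 16 3-methoxy-4-(triisopropylsilyloxy)benzoic acid
Product: 18 tert-butyl (3R,6E)-9-(1,3-dioxolan-2-yl)-3-{[3-methoxy-4-(triisopropylsilyloxy)benzoyl]oxy}-2,2,6-trimethylnon-6-enoate, via mixed anhydride 17 (not isolated)
Conditions: 16 (1.5 equiv), 2,4,6-Cl3C6H2COCl, Et3N, toluene, 23 °C; then 13, DMAP (2 equiv), 23 → 50 °C
Reagents that add atoms: none
Why: Yamaguchi esterification; the mixed anhydride 17 passes the aroyl group to DMAP and then to the hindered secondary alcohol. The C5–O bond is not broken, so the configuration is kept, and the β-hydroxy ester cannot eliminate because C4 bears no hydrogen.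

**Step 8**
Reactants: 18 tert-butyl (3R,6E)-9-(1,3-dioxolan-2-yl)-3-{[3-methoxy-4-(triisopropylsilyloxy)benzoyl]oxy}-2,2,6-trimethylnon-6-enoate
Product: 20 (3R,6E)-3-{[3-methoxy-4-(triisopropylsilyloxy)benzoyl]oxy}-2,2,6-trimethyl-10-oxodec-6-enoic acid, via silyl ester lutidinium salt 19 (not isolated)
Conditions: Me3SiOTf (4 equiv), 2,6-lutidine (6 equiv), CH2Cl2, 0 → 23 °C; then H2O, 0 °C; pH 4 buffer
Reagents that add atoms: water, O
Why: Two known silyl triflate reactions run in one flask; Me3SiOTf with 2,6-lutidine turns a tert-butyl ester into its trimethylsilyl ester with loss of isobutene, and opens an aldehyde-derived dioxolane to an oxocarbenium ion that the base traps as a pyridinium salt, and water then releases the acid and the aldehyde. No strong protic acid is present, so the trisubstituted olefin, the aryl silyl ether and the aroate should survive.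

**Step 9**
Reactants: 20 (3R,6E)-3-{[3-methoxy-4-(triisopropylsilyloxy)benzoyl]oxy}-2,2,6-trimethyl-10-oxodec-6-enoic acid
Product: 21 (3R,6E)-10-hydroxy-3-{[3-methoxy-4-(triisopropylsilyloxy)benzoyl]oxy}-2,2,6-trimethyldodec-6-en-11-ynoic acid (both C10 epimers)
Conditions: HC≡CMgBr (3 equiv), THF, −78 → −20 °C; 1 M HCl to pH 3, 0 °C
Reagents that add atoms: ethynylmagnesium bromide, C#C[Mg]Br
Why: Grignard addition of an acetylide to an aldehyde; the first equivalent deprotonates the acid to a hindered, unreactive carboxylate, and a second adds to the aldehyde far faster than to the electron-rich aryl ester at low temperature. The new carbinol at C1 of the ring numbering is formed as both epimers and is oxidised in step 10.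

**Step 10**
Reactants: 21 (3R,6E)-10-hydroxy-3-{[3-methoxy-4-(triisopropylsilyloxy)benzoyl]oxy}-2,2,6-trimethyldodec-6-en-11-ynoic acid
Product: 22 (3R,6E)-3-{[3-methoxy-4-(triisopropylsilyloxy)benzoyl]oxy}-2,2,6-trimethyl-10-oxododec-6-en-11-ynoic acid
Conditions: Dess–Martin periodinane (1.3 equiv), CH2Cl2, 0 → 23 °C; filtration through silica gel
Reagents that add atoms: none
Why: Dess–Martin oxidation of a secondary propargylic alcohol to the terminal ynone under neutral conditions that tolerate the free acid, the olefin and the silyl ether; the non-aqueous work-up keeps nucleophiles away from the ynone.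

**Step 11**
Reactants: 22 (3R,6E)-3-{[3-methoxy-4-(triisopropylsilyloxy)benzoyl]oxy}-2,2,6-trimethyl-10-oxododec-6-en-11-ynoic acid
Product: 23 (3R,6E,11E)-3-{[3-methoxy-4-(triisopropylsilyloxy)benzoyl]oxy}-2,2,6-trimethyl-10-oxo-12-(phenylsulfonyl)dodeca-6,11-dienoic acid
Conditions: PhSO2Na (1.3 equiv), AcOH (2 equiv), THF/H2O (4:1), 0 → 23 °C
Reagents that add atoms: sodium benzenesulfinate, [Na+].[O-]S(=O)c1ccccc1
Why: Conjugate addition of benzenesulfinate through sulfur to the ynone and protonation by acetic acid, a known route to β-sulfonyl enones; reversible sulfinate addition–elimination should settle the olefin in the more stable E form, and the geometry is in any case not carried into step 12.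

**Step 12**
Reactants: 23 (3R,6E,11E)-3-{[3-methoxy-4-(triisopropylsilyloxy)benzoyl]oxy}-2,2,6-trimethyl-10-oxo-12-(phenylsulfonyl)dodeca-6,11-dienoic acid
Product: 25 (1R,3E,8E)-2,2,9-trimethyl-5-oxocycloundeca-3,8-dien-1-yl 3-methoxy-4-(triisopropylsilyloxy)benzoate, via caesium carboxylate 24 (not isolated)
Conditions: Ir[dF(CF3)ppy]2(dtbbpy)PF6 (2 mol%), CsHCO3 (1.2 equiv), degassed DMF, 450 nm LEDs, 25 °C; 23 added over 10 h by syringe pump (final 1 mM)
Reagents that add atoms: none
Why: Proposed new method: the excited trivalent iridium complex oxidises carboxylate 24 by single-electron transfer, CO2 is lost, and the nucleophilic tertiary radical at C4 adds to C3 of the β-sulfonyl enone, the carbon that carries the sulfonyl group, because this gives the delocalised α-keto radical at C2, which then expels PhSO2• by β-scission; the divalent iridium complex reduces PhSO2• to sulfinate and closes the cycle. The closest known reaction types are the intermolecular photoredox decarboxylative alkenylation of carboxylic acids with vinyl sulfones, the decarboxylative radical macrocyclisation of peptides onto acrylamides, and conjugate additions of tertiary radicals that create quaternary carbons; none of them has closed an eleven-membered carbocycle. The ring closes in the 11-endo-trig mode, with both olefinic carbons C2 and C3 ending inside the ring. No stereocentre is formed; C5 is not part of the radical and keeps its R configuration, and the E geometry of C2=C3 should follow from β-scission through the conformer of the adduct radical that places the quaternary C4 anti to the carbonyl group. The step needs selectivity for C3 over 6-endo or 5-exo attack on the unactivated C8=C9 olefin and over intermolecular addition; what secures it is the polarity match between the electron-rich tertiary radical and the doubly activated acceptor, the chain folding favoured by the gem-dimethyl and acyloxy substituents, and a substrate concentration near 1 mM kept low by slow addition. The triisopropylsilyl ether keeps the phenol from quenching the photocatalyst, and a 1,2-acyloxy shift of the β-acyloxy radical is not expected because it would turn a tertiary radical into a secondary one.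

**Step 13**
Reactants: 25 (1R,3E,8E)-2,2,9-trimethyl-5-oxocycloundeca-3,8-dien-1-yl 3-methoxy-4-(triisopropylsilyloxy)benzoate
Product: 26 (1R,3E,8E)-2,2,9-trimethyl-5-methylidenecycloundeca-3,8-dien-1-yl 3-methoxy-4-(triisopropylsilyloxy)benzoate
Conditions: Zn, CH2Br2, TiCl4, THF/CH2Cl2, 0 → 23 °C
Reagents that add atoms: dibromomethane, BrCBr
Why: Takai–Lombardo methylenation; the zinc and titanium methylene reagent is non-basic and adds 1,2 to ketones and enones while leaving esters alone at this temperature, so C1=O becomes C1=CH2 without attack on the aroate, without enolisation towards C11 and without any effect on C5.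

**Step 14**
Reactants: 26 (1R,3E,8E)-2,2,9-trimethyl-5-methylidenecycloundeca-3,8-dien-1-yl 3-methoxy-4-(triisopropylsilyloxy)benzoate
Product: 27 (1R,3E,8E)-2,2,9-trimethyl-5-methylidenecycloundeca-3,8-dien-1-yl 4-hydroxy-3-methoxybenzoate
Conditions: Bu4NF (1.1 equiv), AcOH (1.1 equiv), THF, 0 °C
Reagents that add atoms: none
Why: Fluoride cleavage of an aryl silyl ether, made easy by the para acyl group that stabilises the departing phenoxide; acetic acid buffers the medium so that the aryl ester is not attacked and the diene meets neither strong acid nor strong base.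

## Compound list

1 | 2-(2-bromoethyl)-1,3-dioxolane | BrCCC1OCCO1 | starting material
2 | methacrolein (2-methylprop-2-enal) | C=C(C)C=O | starting material
3 | [2-(1,3-dioxolan-2-yl)ethyl]magnesium bromide | Br[Mg]CCC1OCCO1 | intermediate
4 | rac-5-(1,3-dioxolan-2-yl)-2-methylpent-1-en-3-ol | C=C(C)C(O)CCC1OCCO1 | intermediate
5 | rac-2-{3-[(1-ethoxyethenyl)oxy]-4-methylpent-4-en-1-yl}-1,3-dioxolane | C=C(OCC)OC(CCC1OCCO1)C(C)=C | intermediate
6 | ethyl (4E)-7-(1,3-dioxolan-2-yl)-4-methylhept-4-enoate | CCOC(=O)CC/C(C)=C/CCC1OCCO1 | intermediate
7 | {[(4E)-7-(1,3-dioxolan-2-yl)-1-ethoxy-4-methylhept-4-en-1-yl]oxy}bis(2-methylpropyl)alumane (C1 epimers) | CCOC(O[Al](CC(C)C)CC(C)C)CC/C(C)=C/CCC1OCCO1 | intermediate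
8 | (4E)-7-(1,3-dioxolan-2-yl)-4-methylhept-4-enal | O=CCC/C(C)=C/CCC1OCCO1 | intermediate
9 | tert-butyl isobutyrate (tert-butyl 2-methylpropanoate) | CC(C)C(=O)OC(C)(C)C | starting material
10 | lithium 1-tert-butoxy-2-methylprop-1-en-1-olate | [Li]OC(OC(C)(C)C)=C(C)C | intermediate
11 | [(1-tert-butoxy-2-methylprop-1-en-1-yl)oxy]trimethylsilane | CC(C)=C(OC(C)(C)C)O[Si](C)(C)C | intermediate
12 | tert-butyl (3R,6E)-9-(1,3-dioxolan-2-yl)-2,2,6-trimethyl-3-(trimethylsilyloxy)non-6-enoate | CC(C)(C)OC(=O)C(C)(C)[C@H](O[Si](C)(C)C)CC/C(C)=C/CCC1OCCO1 | intermediate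
13 | tert-butyl (3R,6E)-9-(1,3-dioxolan-2-yl)-3-hydroxy-2,2,6-trimethylnon-6-enoate | CC(C)(C)OC(=O)C(C)(C)[C@H](O)CC/C(C)=C/CCC1OCCO1 | intermediate
14 | vanillic acid (4-hydroxy-3-methoxybenzoic acid) | COc1cc(C(=O)O)ccc1O | starting material
15 | triisopropylsilyl 3-methoxy-4-(triisopropylsilyloxy)benzoate | COc1cc(C(=O)O[Si](C(C)C)(C(C)C)C(C)C)ccc1O[Si](C(C)C)(C(C)C)C(C)C | intermediate
16 | 3-methoxy-4-(triisopropylsilyloxy)benzoic acid | COc1cc(C(=O)O)ccc1O[Si](C(C)C)(C(C)C)C(C)C | intermediate
17 | 3-methoxy-4-(triisopropylsilyloxy)benzoic 2,4,6-trichlorobenzoic anhydride | COc1cc(C(=O)OC(=O)c2c(Cl)cc(Cl)cc2Cl)ccc1O[Si](C(C)C)(C(C)C)C(C)C | intermediate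
18 | tert-butyl (3R,6E)-9-(1,3-dioxolan-2-yl)-3-{[3-methoxy-4-(triisopropylsilyloxy)benzoyl]oxy}-2,2,6-trimethylnon-6-enoate | CC(C)(C)OC(=O)C(C)(C)[C@H](OC(=O)c1ccc(O[Si](C(C)C)(C(C)C)C(C)C)c(OC)c1)CC/C(C)=C/CCC1OCCO1 | intermediate
19 | trimethylsilyl (3R,6E)-10-(2,6-dimethylpyridinium-1-yl)-3-{[3-methoxy-4-(triisopropylsilyloxy)benzoyl]oxy}-2,2,6-trimethyl-10-[2-(trimethylsilyloxy)ethoxy]dec-6-enoate triflate (C10 epimers) | C[Si](C)(C)OC(=O)C(C)(C)[C@H](OC(=O)c1ccc(O[Si](C(C)C)(C(C)C)C(C)C)c(OC)c1)CC/C(C)=C/CCC(OCCO[Si](C)(C)C)[n+]1c(C)cccc1C.[O-]S(=O)(=O)C(F)(F)F | intermediate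
20 | (3R,6E)-3-{[3-methoxy-4-(triisopropylsilyloxy)benzoyl]oxy}-2,2,6-trimethyl-10-oxodec-6-enoic acid | OC(=O)C(C)(C)[C@H](OC(=O)c1ccc(O[Si](C(C)C)(C(C)C)C(C)C)c(OC)c1)CC/C(C)=C/CCC=O | intermediate
21 | (3R,6E)-10-hydroxy-3-{[3-methoxy-4-(triisopropylsilyloxy)benzoyl]oxy}-2,2,6-trimethyldodec-6-en-11-ynoic acid (C10 epimers) | OC(=O)C(C)(C)[C@H](OC(=O)c1ccc(O[Si](C(C)C)(C(C)C)C(C)C)c(OC)c1)CC/C(C)=C/CCC(O)C#C | intermediate
22 | (3R,6E)-3-{[3-methoxy-4-(triisopropylsilyloxy)benzoyl]oxy}-2,2,6-trimethyl-10-oxododec-6-en-11-ynoic acid | OC(=O)C(C)(C)[C@H](OC(=O)c1ccc(O[Si](C(C)C)(C(C)C)C(C)C)c(OC)c1)CC/C(C)=C/CCC(=O)C#C | intermediate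
23 | (3R,6E,11E)-3-{[3-methoxy-4-(triisopropylsilyloxy)benzoyl]oxy}-2,2,6-trimethyl-10-oxo-12-(phenylsulfonyl)dodeca-6,11-dienoic acid | OC(=O)C(C)(C)[C@H](OC(=O)c1ccc(O[Si](C(C)C)(C(C)C)C(C)C)c(OC)c1)CC/C(C)=C/CCC(=O)/C=C/S(=O)(=O)c1ccccc1 | intermediate
24 | caesium (3R,6E,11E)-3-{[3-methoxy-4-(triisopropylsilyloxy)benzoyl]oxy}-2,2,6-trimethyl-10-oxo-12-(phenylsulfonyl)dodeca-6,11-dienoate | [Cs+].[O-]C(=O)C(C)(C)[C@H](OC(=O)c1ccc(O[Si](C(C)C)(C(C)C)C(C)C)c(OC)c1)CC/C(C)=C/CCC(=O)/C=C/S(=O)(=O)c1ccccc1 | intermediate
25 | (1R,3E,8E)-2,2,9-trimethyl-5-oxocycloundeca-3,8-dien-1-yl 3-methoxy-4-(triisopropylsilyloxy)benzoate | O=C1/C=C/C(C)(C)[C@H](OC(=O)c2ccc(O[Si](C(C)C)(C(C)C)C(C)C)c(OC)c2)CC/C(C)=C/CC1 | intermediate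
26 | (1R,3E,8E)-2,2,9-trimethyl-5-methylidenecycloundeca-3,8-dien-1-yl 3-methoxy-4-(triisopropylsilyloxy)benzoate | C=C1/C=C/C(C)(C)[C@H](OC(=O)c2ccc(O[Si](C(C)C)(C(C)C)C(C)C)c(OC)c2)CC/C(C)=C/CC1 | intermediate
27 | (1R,3E,8E)-2,2,9-trimethyl-5-methylidenecycloundeca-3,8-dien-1-yl 4-hydroxy-3-methoxybenzoate | C=C1/C=C/C(C)(C)[C@H](OC(=O)c2ccc(O)c(OC)c2)CC/C(C)=C/CC1 | target

## Step count and least certain steps

Total: 14 steps. Longest linear sequence: 12 steps (1, 2, 3, 5, 7, 8, 9, 10, 11, 12, 13, 14); steps 4 and 6 are side branches.

**Step 12 (key step).** The most likely failure is that the tertiary C4 radical cyclises onto the nearby C8=C9 olefin (6-endo or 5-exo) before it reaches C3, because closing an eleven-membered ring is entropically and enthalpically costly and the two rates are expected to be of the same order. Further losses could come from intermolecular addition leading to oligomers, from hydrogen-atom abstraction giving the reduced open chain, and from dark oxa-Michael addition–elimination of the carboxylate on the sulfonyl enone.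

The fallback uses known chemistry and closes the ring at C1–C2 instead; it sets out from 13 and returns at 25.
- LiAlH4 in THF would reduce the tert-butyl ester to (3R,6E)-9-(1,3-dioxolan-2-yl)-2,2,6-trimethylnon-6-ene-1,3-diol F1.
- Selective oxidation of the primary alcohol (TEMPO, PhI(OAc)2) would give (3R,6E)-9-(1,3-dioxolan-2-yl)-3-hydroxy-2,2,6-trimethylnon-6-enal F2, whose aldehyde carbon is the future C3.
- Takai olefination (CrCl2, CHI3) would give (1E,4R,7E)-10-(1,3-dioxolan-2-yl)-1-iodo-3,3,7-trimethyldeca-1,7-dien-4-ol F3.
- Yamaguchi acylation with 16 would give (1E,4R,7E)-10-(1,3-dioxolan-2-yl)-1-iodo-3,3,7-trimethyldeca-1,7-dien-4-yl 3-methoxy-4-(triisopropylsilyloxy)benzoate F4.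
- Transacetalisation (pyridinium tosylate, wet acetone) would free (1E,4R,7E)-1-iodo-3,3,7-trimethyl-11-oxoundeca-1,7-dien-4-yl 3-methoxy-4-(triisopropylsilyloxy)benzoate F5.
- Nozaki–Hiyama–Kishi macrocyclisation (CrCl2, catalytic NiCl2, DMSO, high dilution) would form C1–C2 and give (1R,3E,8E)-5-hydroxy-2,2,9-trimethylcycloundeca-3,8-dien-1-yl 3-methoxy-4-(triisopropylsilyloxy)benzoate F6 as both carbinol epimers.
- Dess–Martin oxidation would converge on 25.

**Step 5.** The bulkier tert-butyl ketene acetal may erode the facial selectivity of the promoter, and the boron Lewis acid may engage the dioxolane. The fallback sets out from 8 and returns at 13 with reduction in place of the aldol as the stereo-determining event. Lithium enolate 10 would add to 8 at −78 °C to give racemic tert-butyl (3RS,6E)-9-(1,3-dioxolan-2-yl)-3-hydroxy-2,2,6-trimethylnon-6-enoate F7. Dess–Martin oxidation would give tert-butyl (6E)-9-(1,3-dioxolan-2-yl)-2,2,6-trimethyl-3-oxonon-6-enoate F8. Corey–Bakshi–Shibata reduction with (S)-2-methyl-CBS-oxazaborolidine and catecholborane, with the quaternary carbon as the large group, should then deliver 13.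

**Step 8.** Running two cleavages in one flask may leave one of them incomplete, or the silyl triflate may start cation–olefin chemistry at the oxocarbenium stage. The fallback sets out from 18 and returns at 20 in two protic stages that can be followed separately. Pyridinium tosylate in wet acetone would give tert-butyl (3R,6E)-3-{[3-methoxy-4-(triisopropylsilyloxy)benzoyl]oxy}-2,2,6-trimethyl-10-oxodec-6-enoate F9. Aqueous H3PO4 (85%) in toluene would then remove the tert-butyl group.

**Step 13.** TiCl4 may induce transannular cyclisation or migration of the newly formed diene, or the reagent may be consumed by the hindered, conjugated ketone too slowly. The fallback sets out from 25 and returns at 26 by Wittig methylenation with Ph3P=CH2 (from Ph3PCH3Br and KOt-Bu, THF, 0 °C), a basic ylide reagent in place of the Lewis acidic metal carbenoid. This fallback makes no new compound (F0).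

## Further compounds

F1 | step 12 | (3R,6E)-9-(1,3-dioxolan-2-yl)-2,2,6-trimethylnon-6-ene-1,3-diol | OCC(C)(C)[C@H](O)CC/C(C)=C/CCC1OCCO1
F2 | step 12 | (3R,6E)-9-(1,3-dioxolan-2-yl)-3-hydroxy-2,2,6-trimethylnon-6-enal | O=CC(C)(C)[C@H](O)CC/C(C)=C/CCC1OCCO1
F3 | step 12 | (1E,4R,7E)-10-(1,3-dioxolan-2-yl)-1-iodo-3,3,7-trimethyldeca-1,7-dien-4-ol | I/C=C/C(C)(C)[C@H](O)CC/C(C)=C/CCC1OCCO1
F4 | step 12 | (1E,4R,7E)-10-(1,3-dioxolan-2-yl)-1-iodo-3,3,7-trimethyldeca-1,7-dien-4-yl 3-methoxy-4-(triisopropylsilyloxy)benzoate | I/C=C/C(C)(C)[C@H](OC(=O)c1ccc(O[Si](C(C)C)(C(C)C)C(C)C)c(OC)c1)CC/C(C)=C/CCC1OCCO1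
F5 | step 12 | (1E,4R,7E)-1-iodo-3,3,7-trimethyl-11-oxoundeca-1,7-dien-4-yl 3-methoxy-4-(triisopropylsilyloxy)benzoate | I/C=C/C(C)(C)[C@H](OC(=O)c1ccc(O[Si](C(C)C)(C(C)C)C(C)C)c(OC)c1)CC/C(C)=C/CCC=O
F6 | step 12 | (1R,3E,8E)-5-hydroxy-2,2,9-trimethylcycloundeca-3,8-dien-1-yl 3-methoxy-4-(triisopropylsilyloxy)benzoate (C5 epimers) | OC1/C=C/C(C)(C)[C@H](OC(=O)c2ccc(O[Si](C(C)C)(C(C)C)C(C)C)c(OC)c2)CC/C(C)=C/CC1
F7 | step 5 | tert-butyl (3RS,6E)-9-(1,3-dioxolan-2-yl)-3-hydroxy-2,2,6-trimethylnon-6-enoate | CC(C)(C)OC(=O)C(C)(C)C(O)CC/C(C)=C/CCC1OCCO1
F8 | step 5 | tert-butyl (6E)-9-(1,3-dioxolan-2-yl)-2,2,6-trimethyl-3-oxonon-6-enoate | CC(C)(C)OC(=O)C(C)(C)C(=O)CC/C(C)=C/CCC1OCCO1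
F9 | step 8 | tert-butyl (3R,6E)-3-{[3-methoxy-4-(triisopropylsilyloxy)benzoyl]oxy}-2,2,6-trimethyl-10-oxodec-6-enoate | CC(C)(C)OC(=O)C(C)(C)[C@H](OC(=O)c1ccc(O[Si](C(C)C)(C(C)C)C(C)C)c(OC)c1)CC/C(C)=C/CCC=O
F0 | step 13 | none | none
A1 | alternative 1 | (3E,8E)-2,2,9-trimethyl-5-methylidenecycloundeca-3,8-dien-1-one | O=C1CC/C(C)=C/CCC(=C)/C=C/C1(C)C
A2 | alternative 1 | (6E,11E)-5,5,12-trimethyl-8-methylidene-1-oxacyclotrideca-6,11-diene-2,4-dione | O=C1CC(=O)OC/C(C)=C/CCC(=C)/C=C/C1(C)C
A3 | alternative 2 | (5E,9R)-9-(4-methoxybenzyloxy)-6,10,10-trimethylcycloundec-5-en-1-one | O=C1CC(C)(C)[C@H](OCc2ccc(OC)cc2)CC/C(C)=C/CCC1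
A4 | alternative 2 | (1R,2S,5R)-1,2-diethenyl-5-[(4-methoxyphenyl)methoxy]-2,6,6-trimethylcycloheptan-1-ol | C=C[C@]1(O)CC(C)(C)[C@H](OCc2ccc(OC)cc2)CC[C@@]1(C)C=C
A5 | alternative 3 | (1R,3E,8E)-2,2,9-trimethyl-5-methylidenecycloundeca-3,8-dien-1-ol | C=C1/C=C/C(C)(C)[C@H](O)CC/C(C)=C/CC1
A6 | alternative 3 | (4E,8Z)-4,11-dimethyl-8-[(trimethylsilyl)methyl]dodeca-4,8,10-trienal | O=CCC/C(C)=C/CC/C(C[Si](C)(C)C)=C/C=C(C)C
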